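**Plan**

1. Retrosynthesis: all thirteen O-benzyl groups are removed last. Ring C of the upper unit is then cut at O1–C2 and C4a–C4, giving 3,5-bis(benzyloxy)phenol and an erythro trans-epoxy carbinol (C2 carbinol, C3–C4 epoxide) carried on C8 of the middle unit. Ring C of the middle unit is cut the same way, back to an 8-formyl catechin.
2. Enabling feature: in each pyran ring, O1 and C4a are the oxygen and ortho carbon of an electron-rich phenol, a 1,3-O,C-binucleophile. In the upper unit this is a phloroglucinol ring A whose two ortho carbons are equivalent. C2 and C4 are both benzylic (to ring B and to ring A of the unit below), so C2–C3–C4 can serve as a 1,3-dielectrophile.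
3. Forward: (+)-catechin → C8 aldehyde → chalcone → epoxy ketone → epoxy alcohol → [3+3] annulation with 3-(benzyloxy)-2-bromophenol (ring C of the middle unit; the bromine marks its C8) → C8 aldehyde → the same four operations → [3+3] annulation with 3,5-bis(benzyloxy)phenol (ring C of the upper unit) → hydrogenolysis.
4. Stereochemistry: the lower unit comes from (+)-catechin. In each new unit, C3 and C4 come from a catalyst-controlled Juliá–Colonna epoxidation and anti opening of the trans-epoxide (3,4-trans). C2 comes from a chelation-controlled erythro-selective ketone reduction followed by Mitsunobu inversion (2,3-cis).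

Key step: step 15

Remark: the target is read as epicatechin-(4β→8)-epifisetinidol-(4β→8)-catechin, (2R,3R,4R) in the upper and middle units and (2R,3S) in the lower unit; compounds 7, 11 and 21 are taken as purchasable. HFIP = (CF3)2CHOH.

**Route**

Step 1
Reactants: 1 (+)-catechin
Product: 2 5,7,3',4'-tetra-O-benzylcatechin
Conditions: BnBr (4.4 equiv), K2CO3, DMF, 0 °C to rt
Reagents that add atoms: benzyl bromide BrCc1ccccc1
Why: Williamson ether synthesis in which K2CO3 ionises only the four phenols, so the secondary C3 alcohol and both stereocentres are left untouched.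

Step 2
Reactants: 2 5,7,3',4'-tetra-O-benzylcatechin
Product: 3 8-bromo-5,7,3',4'-tetra-O-benzylcatechin
Conditions: NBS (1.0 equiv), CH2Cl2, −78 °C to 0 °C
Reagents that add atoms: N-bromosuccinimide O=C1CCC(=O)N1Br
Why: Electrophilic aromatic bromination; the phloroglucinol-type ring A is the most nucleophilic arene, and in 5,7-di-O-benzyl flavan-3-ols NBS is known to attack C8 in preference to C6.

Step 3
Reactants: 3 8-bromo-5,7,3',4'-tetra-O-benzylcatechin
Product: 4 8-bromo-3,5,7,3',4'-penta-O-benzylcatechin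
Conditions: NaH, BnBr, DMF, 0 °C to rt
Reagents that add atoms: benzyl bromide BrCc1ccccc1
Why: Williamson ether synthesis on the C3 alkoxide, which removes the last acidic proton before the organolithium and Mitsunobu steps.

Step 4
Reactants: 4 8-bromo-3,5,7,3',4'-penta-O-benzylcatechin
Product: 6 penta-O-benzylcatechin-8-carbaldehyde, via 8-lithio-penta-O-benzylcatechin 5 (not isolated)
Conditions: t-BuLi (2.1 equiv), THF, −78 °C; DMF, −78 to 0 °C; H2O
Reagents that add atoms: N,N-dimethylformamide CN(C)C=O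
Why: Bromine–lithium exchange followed by formylation of the aryllithium with DMF (Bouveault aldehyde synthesis); exchange at −78 °C outruns deprotonation of the benzyl ethers, and the bromide fixes the position.

Step 5
Reactants: 6 penta-O-benzylcatechin-8-carbaldehyde, 7 1-[3,4-bis(benzyloxy)phenyl]ethanone
Product: 8 chalcone A
Conditions: KOH, EtOH/THF, rt
Reagents that add atoms: none
Why: Claisen–Schmidt condensation of a non-enolisable aldehyde with the methyl ketone; dehydration of the aldol should give the conjugated (E)-enone.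

Step 6
Reactants: 8 chalcone A
Product: 9 epoxy ketone A
Conditions: poly-L-leucine, urea–H2O2, DBU, THF, rt
Reagents that add atoms: hydrogen peroxide (from its urea adduct) OO
Why: Juliá–Colonna epoxidation (conjugate addition of hydroperoxide, then ring closure) attacks only the electron-poor enone and spares the electron-rich arenes; the L-peptide is the antipode that gives (2R,3S)-epoxychalcone from chalcone itself, which sets what become C3 and C4 of the middle unit.

Step 7
Reactants: 9 epoxy ketone A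
Product: 10 epoxy alcohol A
Conditions: Zn(BH4)2, Et2O/THF, −30 °C; aq. NaHCO3; crude product used at once
Reagents that add atoms: none
Why: Chelation-controlled reduction of an α,β-epoxy ketone, in which zinc bridges the carbonyl and epoxide oxygens and hydride attacks the open face, should give the erythro epoxy alcohol whose (S)-carbinol becomes C2 after inversion.

Step 8
Reactants: 11 2-bromoresorcinol
Product: 12 3-(benzyloxy)-2-bromophenol
Conditions: BnBr (1.0 equiv), K2CO3, acetone, reflux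
Reagents that add atoms: benzyl bromide BrCc1ccccc1
Why: Williamson ether synthesis on a symmetric diphenol run to partial conversion; the mono-ether is separated from the bis-ether and unchanged 11.

Step 9
Reactants: 10 epoxy alcohol A, 12 3-(benzyloxy)-2-bromophenol
Product: 14 dimer bromide (middle 3-OH free), via aryl glycidyl ether A 13 (not isolated)
Conditions: PPh3, DIAD, toluene, 0 °C to rt; then HFIP, 0 °C to rt
Reagents that add atoms: none
Why: Mitsunobu etherification (SN2, inversion at the carbinol, giving 2R) is followed in the same flask by HFIP-promoted intramolecular Friedel–Crafts epoxy-arene cyclisation (6-endo, anti opening at the benzylic epoxide carbon, giving 3,4-trans), and the bromine leaves only the carbon para to the benzyloxy group open for ring closure.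

Step 10
Reactants: 14 dimer bromide (middle 3-OH free)
Product: 15 dimer bromide 3-O-benzyl ether
Conditions: NaH, BnBr, n-Bu4NI (cat.), DMF, 0 °C to rt
Reagents that add atoms: benzyl bromide BrCc1ccccc1
Why: Williamson ether synthesis with iodide catalysis masks the hindered axial C3 hydroxyl, the only OH, so that it cannot interfere in the later organolithium and Mitsunobu steps.

Step 11
Reactants: 15 dimer bromide 3-O-benzyl ether
Product: 17 dimer aldehyde, via dimer aryllithium 16 (not isolated)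
Conditions: t-BuLi (2.1 equiv), THF, −78 °C; DMF, −78 to 0 °C; H2O
Reagents that add atoms: N,N-dimethylformamide CN(C)C=O
Why: Bromine–lithium exchange and DMF formylation as in step 4; the aryllithium can form only at the carbon that carried bromine, which is C8 of the middle unit.

Step 12
Reactants: 17 dimer aldehyde, 7 1-[3,4-bis(benzyloxy)phenyl]ethanone
Product: 18 chalcone B
Conditions: KOH, EtOH/THF, rt to 40 °C
Reagents that add atoms: none
Why: Claisen–Schmidt condensation as in step 5; benzyl ethers are inert to hydroxide and the (E)-enone is the thermodynamic product.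

Step 13
Reactants: 18 chalcone B
Product: 19 epoxy ketone B
Conditions: poly-L-leucine, urea–H2O2, DBU, THF, rt
Reagents that add atoms: hydrogen peroxide (from its urea adduct) OO
Why: Juliá–Colonna epoxidation as in step 6; the peptide catalyst, not the remote stereocentres of the dimer, should select the enone face and set C3 and C4 of the upper unit as the trans (2R,3S)-epoxide.

Step 14
Reactants: 19 epoxy ketone B
Product: 20 epoxy alcohol B
Conditions: Zn(BH4)2, Et2O/THF, −30 °C; aq. NaHCO3; crude product used at once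
Reagents that add atoms: none
Why: Chelation-controlled erythro-selective reduction of the α,β-epoxy ketone as in step 7 should set the (S)-carbinol that becomes C2 of the upper unit after inversion.

Step 15
Reactants: 20 epoxy alcohol B, 21 3,5-bis(benzyloxy)phenol
Product: 23 trideca-O-benzyl trimer (upper 3-OH free), via aryl glycidyl ether B 22 (not isolated)
Conditions: 21 (1.05 equiv), PPh3, DIAD, toluene, 0 °C to rt; then HFIP, 0 °C to rt
Reagents that add atoms: none
Why: PPh3/DIAD turns the C2 carbinol of 20 into an oxyphosphonium ion that 21 displaces through oxygen in an SN2 Mitsunobu etherification (O1–C2, inversion to 2R; the neighbouring epoxide withdraws electron density and holds back ionisation of this 3,4-dialkoxybenzylic centre), and in the ionising, hydrogen-bond-donating HFIP the tethered 3,5-dibenzyloxyphenoxy ring of 22 then attacks the epoxide carbon C4 in an intramolecular Friedel–Crafts epoxy-arene cyclisation (C4a–C4). The closest known reaction types are the Mitsunobu aryl ether synthesis with secondary benzylic alcohols and the HFIP-promoted cyclisation of aryl trans-3-arylglycidyl ethers to trans-4-arylchroman-3-ols. Ring C of the upper unit closes in the 6-endo epoxide-opening mode, preferred over 5-exo attack at C3 because only C4 is benzylic and its cationic character is stabilised by the 2,6-dioxygenated ring A of the middle unit. C3 (3R) is carried over from the epoxide, C4 (4R) arises by anti opening of the trans-epoxide (3,4-trans), and C2 by Mitsunobu inversion of the erythro carbinol (2,3-cis). No regiocontrol is needed because the two carbons ortho to the ether oxygen of the C2v-symmetric phenoxy ring are equivalent and each is activated by three oxygen substituents; should the epoxide ionise fully before C–C bond formation, the half-chair with the middle unit pseudo-axial at C4 (away from the peri 5-benzyloxy group) and anti to the C3 oxygen still leads to the 3,4-trans product.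

Step 16
Reactants: 23 trideca-O-benzyl trimer (upper 3-OH free)
Product: 24 epicatechin-(4β→8)-epifisetinidol-(4β→8)-catechin
Conditions: H2 (1 atm), Pd(OH)2/C, THF/MeOH/H2O, rt
Reagents that add atoms: none
Why: Catalytic hydrogenolysis should remove all thirteen O-benzyl groups, while the chroman C–O bonds and the doubly benzylic interflavan C–C bonds are known to survive these conditions in benzylated procyanidins.

**Compound list**

1 | (+)-catechin, (2R,3S)-2-(3,4-dihydroxyphenyl)chromane-3,5,7-triol | Oc1cc(O)c2c(c1)O[C@H](c1ccc(O)c(O)c1)[C@@H](O)C2 | starting material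
2 | 5,7,3',4'-tetra-O-benzylcatechin | c5c(OCc9ccccc9)cc(OCc9ccccc9)c6c5O[C@H](c8ccc(OCc9ccccc9)c(OCc9ccccc9)c8)[C@@H](O)C6 | intermediate
3 | 8-bromo-5,7,3',4'-tetra-O-benzylcatechin | Brc5c(OCc9ccccc9)cc(OCc9ccccc9)c6c5O[C@H](c8ccc(OCc9ccccc9)c(OCc9ccccc9)c8)[C@@H](O)C6 | intermediate
4 | 8-bromo-3,5,7,3',4'-penta-O-benzylcatechin | Brc5c(OCc9ccccc9)cc(OCc9ccccc9)c6c5O[C@H](c8ccc(OCc9ccccc9)c(OCc9ccccc9)c8)[C@@H](OCc9ccccc9)C6 | intermediate
5 | 8-lithio-3,5,7,3',4'-penta-O-benzylcatechin | [Li]c5c(OCc9ccccc9)cc(OCc9ccccc9)c6c5O[C@H](c8ccc(OCc9ccccc9)c(OCc9ccccc9)c8)[C@@H](OCc9ccccc9)C6 | intermediate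
6 | 3,5,7,3',4'-penta-O-benzylcatechin-8-carbaldehyde | O=Cc5c(OCc9ccccc9)cc(OCc9ccccc9)c6c5O[C@H](c8ccc(OCc9ccccc9)c(OCc9ccccc9)c8)[C@@H](OCc9ccccc9)C6 | intermediate
7 | 1-[3,4-bis(benzyloxy)phenyl]ethanone | CC(=O)c1ccc(OCc2ccccc2)c(OCc2ccccc2)c1 | starting material
8 | chalcone A, (E)-1-[3,4-bis(benzyloxy)phenyl]-3-(penta-O-benzylcatechin-8-yl)prop-2-en-1-one | O=C(c8ccc(OCc9ccccc9)c(OCc9ccccc9)c8)/C=C/c5c(OCc9ccccc9)cc(OCc9ccccc9)c6c5O[C@H](c8ccc(OCc9ccccc9)c(OCc9ccccc9)c8)[C@@H](OCc9ccccc9)C6 | intermediate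
9 | epoxy ketone A, [3,4-bis(benzyloxy)phenyl][(2R,3S)-3-(penta-O-benzylcatechin-8-yl)oxiran-2-yl]methanone (trans-epoxide) | O=C(c8ccc(OCc9ccccc9)c(OCc9ccccc9)c8)[C@@H]7O[C@H]7c5c(OCc9ccccc9)cc(OCc9ccccc9)c6c5O[C@H](c8ccc(OCc9ccccc9)c(OCc9ccccc9)c8)[C@@H](OCc9ccccc9)C6 | intermediate
10 | epoxy alcohol A, (S)-[3,4-bis(benzyloxy)phenyl][(2S,3S)-3-(penta-O-benzylcatechin-8-yl)oxiran-2-yl]methanol (erythro; same epoxide as in 9, the descriptor at oxirane C2 changes by the priority rule only) | O[C@@H](c8ccc(OCc9ccccc9)c(OCc9ccccc9)c8)[C@@H]7O[C@H]7c5c(OCc9ccccc9)cc(OCc9ccccc9)c6c5O[C@H](c8ccc(OCc9ccccc9)c(OCc9ccccc9)c8)[C@@H](OCc9ccccc9)C6 | intermediate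
11 | 2-bromoresorcinol (2-bromobenzene-1,3-diol) | Oc1cccc(O)c1Br | starting material
12 | 3-(benzyloxy)-2-bromophenol | Oc1cccc(OCc2ccccc2)c1Br | intermediate
13 | aryl glycidyl ether A: 3-(benzyloxy)-2-bromophenyl ether of 10 with inverted (R) ether carbon, epoxide unchanged | Brc3c(OCc9ccccc9)cccc3O[C@H](c8ccc(OCc9ccccc9)c(OCc9ccccc9)c8)[C@@H]7O[C@H]7c5c(OCc9ccccc9)cc(OCc9ccccc9)c6c5O[C@H](c8ccc(OCc9ccccc9)c(OCc9ccccc9)c8)[C@@H](OCc9ccccc9)C6 | intermediate
14 | dimer bromide: 8-bromo-7,3',4'-tri-O-benzyl-epifisetinidol-(4β→8)-3,5,7,3',4'-penta-O-benzylcatechin, new unit (2R,3R,4R), its 3-OH free | Brc3c(OCc9ccccc9)ccc4c3O[C@H](c8ccc(OCc9ccccc9)c(OCc9ccccc9)c8)[C@H](O)[C@H]4c5c(OCc9ccccc9)cc(OCc9ccccc9)c6c5O[C@H](c8ccc(OCc9ccccc9)c(OCc9ccccc9)c8)[C@@H](OCc9ccccc9)C6 | intermediate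
15 | dimer bromide 3-O-benzyl ether (nona-O-benzyl) | Brc3c(OCc9ccccc9)ccc4c3O[C@H](c8ccc(OCc9ccccc9)c(OCc9ccccc9)c8)[C@H](OCc9ccccc9)[C@H]4c5c(OCc9ccccc9)cc(OCc9ccccc9)c6c5O[C@H](c8ccc(OCc9ccccc9)c(OCc9ccccc9)c8)[C@@H](OCc9ccccc9)C6 | intermediate
16 | dimer aryllithium (lithium at C8 of the epifisetinidol unit) | [Li]c3c(OCc9ccccc9)ccc4c3O[C@H](c8ccc(OCc9ccccc9)c(OCc9ccccc9)c8)[C@H](OCc9ccccc9)[C@H]4c5c(OCc9ccccc9)cc(OCc9ccccc9)c6c5O[C@H](c8ccc(OCc9ccccc9)c(OCc9ccccc9)c8)[C@@H](OCc9ccccc9)C6 | intermediate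
17 | dimer aldehyde (formyl at C8 of the epifisetinidol unit) | O=Cc3c(OCc9ccccc9)ccc4c3O[C@H](c8ccc(OCc9ccccc9)c(OCc9ccccc9)c8)[C@H](OCc9ccccc9)[C@H]4c5c(OCc9ccccc9)cc(OCc9ccccc9)c6c5O[C@H](c8ccc(OCc9ccccc9)c(OCc9ccccc9)c8)[C@@H](OCc9ccccc9)C6 | intermediate
18 | chalcone B, (E)-enone from 17 and 7 | O=C(c8ccc(OCc9ccccc9)c(OCc9ccccc9)c8)/C=C/c3c(OCc9ccccc9)ccc4c3O[C@H](c8ccc(OCc9ccccc9)c(OCc9ccccc9)c8)[C@H](OCc9ccccc9)[C@H]4c5c(OCc9ccccc9)cc(OCc9ccccc9)c6c5O[C@H](c8ccc(OCc9ccccc9)c(OCc9ccccc9)c8)[C@@H](OCc9ccccc9)C6 | intermediate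
19 | epoxy ketone B, trans (2R,3S)-oxirane with the aroyl group on C2 and the dimer on C3 | O=C(c8ccc(OCc9ccccc9)c(OCc9ccccc9)c8)[C@@H]7O[C@H]7c3c(OCc9ccccc9)ccc4c3O[C@H](c8ccc(OCc9ccccc9)c(OCc9ccccc9)c8)[C@H](OCc9ccccc9)[C@H]4c5c(OCc9ccccc9)cc(OCc9ccccc9)c6c5O[C@H](c8ccc(OCc9ccccc9)c(OCc9ccccc9)c8)[C@@H](OCc9ccccc9)C6 | intermediate
20 | epoxy alcohol B, erythro: (S)-carbinol on a (2S,3S)-oxirane (same epoxide as in 19) | O[C@@H](c8ccc(OCc9ccccc9)c(OCc9ccccc9)c8)[C@@H]7O[C@H]7c3c(OCc9ccccc9)ccc4c3O[C@H](c8ccc(OCc9ccccc9)c(OCc9ccccc9)c8)[C@H](OCc9ccccc9)[C@H]4c5c(OCc9ccccc9)cc(OCc9ccccc9)c6c5O[C@H](c8ccc(OCc9ccccc9)c(OCc9ccccc9)c8)[C@@H](OCc9ccccc9)C6 | intermediate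
21 | 3,5-bis(benzyloxy)phenol | Oc1cc(OCc2ccccc2)cc(OCc2ccccc2)c1 | starting material
22 | aryl glycidyl ether B: 3,5-bis(benzyloxy)phenyl ether of 20 with inverted (R) ether carbon, epoxide unchanged | O(Cc9ccccc9)c1cc(OCc9ccccc9)cc(c1)O[C@H](c8ccc(OCc9ccccc9)c(OCc9ccccc9)c8)[C@@H]7O[C@H]7c3c(OCc9ccccc9)ccc4c3O[C@H](c8ccc(OCc9ccccc9)c(OCc9ccccc9)c8)[C@H](OCc9ccccc9)[C@H]4c5c(OCc9ccccc9)cc(OCc9ccccc9)c6c5O[C@H](c8ccc(OCc9ccccc9)c(OCc9ccccc9)c8)[C@@H](OCc9ccccc9)C6 | intermediate
23 | trideca-O-benzyl trimer: 5,7,3',4'-tetra-O-benzyl-epicatechin-(4β→8)-3,7,3',4'-tetra-O-benzyl-epifisetinidol-(4β→8)-penta-O-benzylcatechin, upper 3-OH free | O(Cc9ccccc9)c1cc(OCc9ccccc9)c2c(c1)O[C@H](c8ccc(OCc9ccccc9)c(OCc9ccccc9)c8)[C@H](O)[C@H]2c3c(OCc9ccccc9)ccc4c3O[C@H](c8ccc(OCc9ccccc9)c(OCc9ccccc9)c8)[C@H](OCc9ccccc9)[C@H]4c5c(OCc9ccccc9)cc(OCc9ccccc9)c6c5O[C@H](c8ccc(OCc9ccccc9)c(OCc9ccccc9)c8)[C@@H](OCc9ccccc9)C6 | intermediate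
24 | epicatechin-(4β→8)-epifisetinidol-(4β→8)-catechin (CNP0270097.1) | Oc1cc(O)c2c(c1)O[C@H](c1ccc(O)c(O)c1)[C@H](O)[C@H]2c1c(O)ccc2c1O[C@H](c1ccc(O)c(O)c1)[C@H](O)[C@H]2c1c(O)cc(O)c2c1O[C@H](c1ccc(O)c(O)c1)[C@@H](O)C2 | target

**Step count and risks**

Total steps: 16. Longest linear sequence: 15 steps (steps 1–7 and 9–16); step 8 is a one-step side branch.

Steps most likely to fail:

1. Step 15. In the Mitsunobu stage the hindered, electron-rich benzylic oxyphosphonium ion may ionise instead of being displaced, so that the C2 configuration leaks towards 2,3-trans material; the acid-labile epoxide may also rearrange before the ring closes. The fallback sets out from 20 and returns at 24, with the order of the two bond formations reversed. The epoxide of 20 is first opened at C4 by a large excess of phloroglucinol in HFIP, an intermolecular Friedel–Crafts alkylation with inversion in which all three ring carbons of the nucleophile are equivalent, to give the phloroglucinol adduct F1. Mitsunobu cyclisation (PPh3, DIAD, THF) then closes O1–C2 by 6-exo-tet displacement of the benzylic C2 carbinol with inversion, giving the 5,7-dihydroxy trimer F2. Hydrogenolysis under the conditions of step 16 should give 24.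

2. Step 9. The 2,4,6-trioxygenated aryl epoxide of 10 is the most easily ionised intermediate of the route; opening to a free cation during the slower Mitsunobu stage would cause rearrangement or loss of the anti stereospecificity at C4. The fallback sets out from 10 and returns at 15. The epoxide is consumed first by Friedel–Crafts opening with excess 2-bromoresorcinol 11 in HFIP (its two open reactive positions are equivalent), giving the bromoresorcinol adduct F3. Mitsunobu cyclisation (PPh3, DIAD, THF) onto the benzylic carbinol with inversion gives the 7-hydroxy dimer bromide F4. Double benzylation (NaH, BnBr, DMF) of its phenol and C3 alcohol gives 15.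

3. Step 13 (and, for the same reason, step 6). Nucleophilic epoxidation of a large, hindered, push-pull deactivated enone on a heterogeneous peptide catalyst may be slow and poorly face-selective. The fallback sets out from 18 and returns at 20, moving the epoxidation to the alcohol oxidation level. Luche reduction (NaBH4, CeCl3·7H2O, MeOH/THF, −20 °C) gives the (R)-allylic alcohol F5 together with the (S)-allylic alcohol F6. Sharpless epoxidation under kinetic-resolution conditions (Ti(OiPr)4, L-(+)-diisopropyl tartrate, t-BuOOH, 4 Å sieves, CH2Cl2, −20 °C) should epoxidise only F5, on the face syn to the carbinol hydrogen, to give the erythro epoxy alcohol 20. Unreacted F6 is returned to 18 by MnO2 oxidation.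

Further compounds
F1 | step 15 | phloroglucinol adduct of 20: 1-[3,4-bis(benzyloxy)phenyl]-3-(2,4,6-trihydroxyphenyl)-3-(dimer-8-yl)propane-1,2-diol from anti opening of the epoxide at C4 | O[C@@H](c8ccc(OCc9ccccc9)c(OCc9ccccc9)c8)[C@H](O)[C@H](c1c(O)cc(O)cc1O)c3c(OCc9ccccc9)ccc4c3O[C@H](c8ccc(OCc9ccccc9)c(OCc9ccccc9)c8)[C@H](OCc9ccccc9)[C@H]4c5c(OCc9ccccc9)cc(OCc9ccccc9)c6c5O[C@H](c8ccc(OCc9ccccc9)c(OCc9ccccc9)c8)[C@@H](OCc9ccccc9)C6
F2 | step 15 | 5,7-dihydroxy analogue of 23 (undeca-O-benzyl trimer) | Oc1cc(O)c2c(c1)O[C@H](c8ccc(OCc9ccccc9)c(OCc9ccccc9)c8)[C@H](O)[C@H]2c3c(OCc9ccccc9)ccc4c3O[C@H](c8ccc(OCc9ccccc9)c(OCc9ccccc9)c8)[C@H](OCc9ccccc9)[C@H]4c5c(OCc9ccccc9)cc(OCc9ccccc9)c6c5O[C@H](c8ccc(OCc9ccccc9)c(OCc9ccccc9)c8)[C@@H](OCc9ccccc9)C6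
F3 | step 9 | bromoresorcinol adduct of 10: 1-[3,4-bis(benzyloxy)phenyl]-3-(3-bromo-2,4-dihydroxyphenyl)-3-(penta-O-benzylcatechin-8-yl)propane-1,2-diol | O[C@@H](c8ccc(OCc9ccccc9)c(OCc9ccccc9)c8)[C@H](O)[C@H](c3ccc(O)c(Br)c3O)c5c(OCc9ccccc9)cc(OCc9ccccc9)c6c5O[C@H](c8ccc(OCc9ccccc9)c(OCc9ccccc9)c8)[C@@H](OCc9ccccc9)C6
F4 | step 9 | 7-hydroxy analogue of 14 (8-bromo-3',4'-di-O-benzyl-epifisetinidol-(4β→8)-penta-O-benzylcatechin) | Brc3c(O)ccc4c3O[C@H](c8ccc(OCc9ccccc9)c(OCc9ccccc9)c8)[C@H](O)[C@H]4c5c(OCc9ccccc9)cc(OCc9ccccc9)c6c5O[C@H](c8ccc(OCc9ccccc9)c(OCc9ccccc9)c8)[C@@H](OCc9ccccc9)C6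
F5 | step 13 | (R,E)-allylic alcohol from 18 | O[C@@H](c8ccc(OCc9ccccc9)c(OCc9ccccc9)c8)/C=C/c3c(OCc9ccccc9)ccc4c3O[C@H](c8ccc(OCc9ccccc9)c(OCc9ccccc9)c8)[C@H](OCc9ccccc9)[C@H]4c5c(OCc9ccccc9)cc(OCc9ccccc9)c6c5O[C@H](c8ccc(OCc9ccccc9)c(OCc9ccccc9)c8)[C@@H](OCc9ccccc9)C6
F6 | step 13 | (S,E)-allylic alcohol from 18 | O[C@H](c8ccc(OCc9ccccc9)c(OCc9ccccc9)c8)/C=C/c3c(OCc9ccccc9)ccc4c3O[C@H](c8ccc(OCc9ccccc9)c(OCc9ccccc9)c8)[C@H](OCc9ccccc9)[C@H]4c5c(OCc9ccccc9)cc(OCc9ccccc9)c6c5O[C@H](c8ccc(OCc9ccccc9)c(OCc9ccccc9)c8)[C@@H](OCc9ccccc9)C6
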